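A fixed percentage of the charge cannot describe these runs: at 40.0 min the winter run reads 53%, the spring run 26% and the noon run 4%, from charges of 7.1 mM, 38 mM and 170 mM.

| flask | solid substrate | remark | time |
|---|---|---|---|
| winter | 7.1 mM | run made earlier |  |
| spring | 38 mM | run made earlier |  |
| noon | 170 mM | run made earlier |  |
| amber | 10 mM |  | 40 min |
| grey | 20 mM |  | 40 min |
| ochre | 40 mM |  | 40 min |
| red | 80 mM |  | 40 min |
| green | 150 mM |  | 40 min |

- winter (time / min: product / %): 8.00: 5; 15.0: 14; 25.0: 32; 30.0: 40; 40.0: 53
- spring (time / min: product / %): 8.00: 1; 15.0: 3; 25.0: 13; 30.0: 18; 40.0: 26
- noon (time / min: product / %): 8.00: 2; 15.0: 1; 25.0: 3; 30.0: 5; 40.0: 4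

(scatter of a reading: 1.5 percentage points)

- solid, in amounts per volume of the solution: solid substrate
- at the start none of the solid substrate is in solution
- "hardly changes" means that all values lie within two and a half points (for a concentration: within two and a half percent of the largest)
- a step back or a flat step of under half a percent of the largest counts as no turn

- [product] at the end for amber, grey, ochre, red, green, in this order
- how that number moves from the first to the last of them (hardly changes / falls all the way / rises all the way / rises, then falls / falls, then rises)

Equal percentages are the zero of the scale, with product growing in step with the charge. The opposite case is equal amounts in mM, and it has a plain physical reading, since the substrate starts wholly undissolved: while solid lies undissolved, the solution need not feel how much more lies beside it.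

The last spring reading stands for 9.88 mM of product, with the scatter of a reading. Call this P, the ceiling: the product at 40 min of a flask that still holds solid, so that its charge no longer counts (zero order in the charge). The noon run is a second way to P, and it gives 6.80 mM, which is 3.08 mM lower.

The scatter shows which way cheats. A scatter of 1.5 percentage points is worth 0.570 mM at the spring charge but 2.55 mM at the noon charge, so the noon figure is looser, and the gap is 1.21 times that noon scatter. Summed over the last two readings, the runs lie closer than the last readings do, with 16.7 mM for spring and 15.3 mM for noon. P therefore stays at the spring value.

This reckoning gives a small charge the winter percentage and a larger one P, and the two rules meet at a charge of 18.6 mM. It puts amber at 5.30 mM, and grey, ochre, red and green at P. The row climbs and then lies flat, which by the stated marks counts as rising all the way.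

The forecast reads 5 mM, 8 mM, 9.8 mM, 9 mM and 7 mM, rises, then falls, lower than this reckoning at green, and holds that “the absolute product passes through a maximum”. The flasks give 5.09 mM, 8.86 mM, 11.0 mM, 11.0 mM and 11.0 mM: rises all the way.

    starting material → intermediate A (k = 4.70 × 10⁻⁴ s⁻¹)
    starting material → product (k = 1.20 × 10⁻⁴ s⁻¹)
    intermediate A ⇌ intermediate B (K = 0.300, k = 1.50 × 10⁻⁴ s⁻¹)
    intermediate A → product (k = 0.00100 s⁻¹)
    solid substrate ⇌ starting material, rate k5*(cs5 - [starting material]) while solid is left; crystals form when [starting material] > cs5 (solubility = 37.0 mM, k = 6.10 × 10⁻⁴ s⁻¹)

In amber at 3.96 min, starting material is made 7.18 times faster than it is used up, each step taken net. At 40.0 min, ochre, red and green, with 10.9%, 55.4% and 76.2% of their charge still solid, hold 17.7 mM, 17.8 mM and 17.8 mM of starting material. Divided by the green charge, P gives 6.59%, and green holds 7.34% of product at 40.0 min.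

(The data were computed from invented constants, and the scatter is random.)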